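| setting | Saturday's | Friday's | Sunday's | Wednesday's |
|---|---|---|---|---|
| substrate | 0.250 M | 0.750 M | 0.250 M | 0.0830 M |
| partner | 0.275 M | 0.275 M | 0.830 M | 0.830 M |
| time |  |  |  | 100 min |

| run | time / min | [target] / M |
|---|---|---|
| Saturday's run | 3.6 | 0.017 |
| Saturday's run | 11 | 0.041 |
| Saturday's run | 21 | 0.071 |
| Saturday's run | 33 | 0.077 |
| Saturday's run | 47 | 0.078 |
| Saturday's run | 63 | 0.087 |
| Saturday's run | 81 | 0.093 |
| Saturday's run | 100 | 0.090 |
| Friday's run | 3.6 | 0.057 |
| Friday's run | 11 | 0.125 |
| Friday's run | 21 | 0.152 |
| Friday's run | 33 | 0.164 |
| Friday's run | 47 | 0.170 |
| Friday's run | 63 | 0.177 |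
| Friday's run | 81 | 0.172 |
| Friday's run | 100 | 0.172 |
| Sunday's run | 3.6 | 0.046 |
| Sunday's run | 11 | 0.087 |
| Sunday's run | 21 | 0.094 |
| Sunday's run | 33 | 0.098 |
| Sunday's run | 47 | 0.100 |
| Sunday's run | 63 | 0.108 |
| Sunday's run | 81 | 0.106 |
| Sunday's run | 100 | 0.120 |

(readings scatter by 0.004 M)

1. order of the initial rate in [partner], near the charge of the Saturday's run, the rate being that where two percent of its substrate are target
2. order of the initial rate in [substrate], near the charge of the Saturday's run, the rate being that where two percent of its substrate are target (one fixed amount of target, the same in the runs compared)
3. target in the Wednesday's run at 100 min, as a share of the substrate charged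

- Overall: substrate + partner -> target.
- Constant volume, constant temperature.
- "The second partner" is partner.
- An order is taken over about fifteen percent of the charge, up and down.

**Early shares.** Read each early reading as a fraction of that flask's substrate charge. At 3.6 min, Saturday's flask stands at 6.80% and Friday's at 7.60%, although Friday's substrate charge is 3.00 times Saturday's. Their gap is smaller than the scatter of 1.60% of Saturday's charge, so take the order in substrate as near one. Sunday's flask, with 3.02 times Saturday's partner, stands at 18.4%, which is 2.71 times Saturday's share, so take the order in partner as near one too.

**The draw.** Define the draw as the target standing late, as a fraction of the partner charged. Averaged from 47 min on, Sunday's flask gives 13.1%. The last readings give 32.7% for Saturday's flask and 62.5% for Friday's. Where the draw is small, assume that, at one partner charge, the partner follows nearly the same course whatever the substrate charge. Substrate then reacts in a pseudo-first-order way along that course, and its fraction turned to target does not depend on its charge.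

**Own reckoning.** Wednesday's flask has Sunday's partner charge and about a third of its substrate. Sunday's draw is lower than the other two, so carry its late fraction of substrate over, taking that average for the share at 100 min: the draw times partner over substrate gives 43.4%. Wednesday's own draw would then be 4.34%.

**The forecast.** It gives orders of 1 in partner and 1.05 in substrate, and 60% for Wednesday's flask, within 46% to 75%. Its ground is that “The fractional yield at 100 min rises as substrate falls”. My 43.4% lies lower than its range.

**The result.** Wednesday's flask gives 42.8% at 100 min, 0.60 percentage points below my figure, with orders of 1.0 in partner and 1.1 in substrate.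

    substrate + partner → target + by-product (0.1104 L mol⁻¹ min⁻¹)
    target + partner → side product (0.07800 L mol⁻¹ min⁻¹)
    2 partner → lost reagent (0.1038 L mol⁻¹ min⁻¹)

At Sunday's charge, the first half-life of partner by its self-loss alone is 5.80 min. Wednesday's draw at 100 min comes to 4.28%, less than Sunday's late average of 13.1%. Friday's flask reads a draw of 62.5%, far more than Wednesday's, with 22.9% of its substrate as target at 100 min.

The runs were computed on assumed constants; noise was put on by code.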